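## Structural features

The target is a 1-aryltetralin cyclolignan in which ring A (C5–C8, with OMe on C6 and free hydroxyls on C7 and C8) is fused through C4a/C8a to the saturated ring B (C1–C4), and C1 carries a 3,4,5-trimethoxyphenyl group through C1′. C1, C2 and C3 are contiguous stereocentres, all S, with the aryl group on C1 cis to the hydroxymethyl carbon C9 on C2 and C9 trans to the hydroxymethyl carbon C10 on C3 (pseudoaxial aryl, two equatorial CH2OH groups). C4 is a plain benzylic methylene bonded to C4a, the ring A carbon para to O7. The C7/C8 catechol is oxidised easily in air and base and must stay masked to the end. No carbonyl group remains next to C1–C3 in the target, so none of the three centres can be corrected late. The real difficulty is twofold: the cis C1/C2 relation at a diarylmethine carbon crowded by the peri oxygen on C8, and the bond from C4 to C4a, a site that is not the most nucleophilic one of the molecule. The key step exploits that C1 is beta and C2 is alpha to C9, so that, while C9 is an acyl group on a chiral oxazolidinone, one auxiliary directs the aryl group to C1 and then C3 to C2 from the same face of an (E)-alkene.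

## Logic of the disconnections

26 ⇒ 25. Restored: the two O–benzyl bonds at O7 and O8 and the C4–O bond. The catechol has to be masked through all basic steps, and the C4 oxygen is the trace of the ring closure. The demand is one hydrogenolysis that cleaves two benzyl ethers and a benzylic C–O bond without touching C1–C3; the para O7–H freed in the same flask activates that C–O bond.

25 ⇒ 24. The C10 alcohol goes back to a tert-butyl ester and the C9 alcohol to its pivalate. C3 must be alpha to a carbonyl group for the ring closure, and O9 must be capped. LiAlH4 has to reduce a hindered ester and an ester protecting group in one operation; after it no centre is epimerisable.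

24 ⇒ 23. Cut: C3–C4 (aldol). C3 is the only carbon alpha to C10 and C4 is an aldehyde on C4a. This opens ring B and removes the C3 centre, which leaves an acyclic chain that carries only C1 and C2. The enolate must bond with C10 trans to C9. Allylic 1,3-strain and thermodynamics both favour this, but only if O9 is not lactonised onto C10: a γ-lactone would put C3 in a five-membered ring whose cis fusion is preferred, and that would give the C3 epimer. This is the reason for the pivalate that is introduced in 19.

23 ⇒ 22 ⇒ 20. Cut: O7–benzyl, then C4–C4a (formylation). With C6 and C8 occupied, C4a is the only position that a free O7–H activates. Ring A returns to the substitution pattern of 1. The formylation must prefer C4a over C5 and over the pendant ring, so O7 must be free while O8 stays capped, and this requires different groups on O7 and O8.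

20 ⇒ 19 ⇒ 18 ⇒ 17. Cut: O7–allyl, O9–pivaloyl, and the C9–N bond to the auxiliary (C9 back to the imide). This returns to the product of the key step. LiBH4 must distinguish the imide from the tert-butyl ester, and the alcohol must be acylated before it can lactonise.

17 ⇒ 12 + 15 + 14. Cut: C1–C1′ and C2–C3. Both centres fall away together and three simple pieces result. The forward step needs 1,4-addition, one enolate geometry, and one auxiliary face for both bond formations. The antipode chosen, (R), is the one that leads to (1S).

15 ⇒ 13. Cut: C1′–Mg; direct magnesium insertion into the aryl bromide.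

12 ⇒ 8 + 10 (through 11, made with 9). Cut: N–C9. The acid must be activated without touching the allyl ether or the (E)-alkene.

8 ⇒ 6 + 7. Cut: the C1=C2 double bond. The condensation must give the (E)-alkene only, because the alkene geometry is translated into the C1/C2 relation.

6 ⇒ 4 + 5, and 4 ⇒ 1 + 2 (through 3). Cut: O8–benzyl, then O7–allyl. The first alkylation must pick one of two neighbouring phenols; the dianion 3 provides the difference in nucleophilicity.

## Other disconnections considered

Alternative 1: The cut runs through C1–C2 and C3–C4, a retro-Diels–Alder of ring B. Forward, racemic 2,3-bis(benzyloxy)-4-methoxy-8-(3,4,5-trimethoxyphenyl)bicyclo[4.2.0]octa-1,3,5-triene A2 would be heated. Conrotatory opening with the aryl group turning outward gives the (E)-o-quinodimethane, which adds endo to (5R)-5-(l-menthyloxy)furan-2(5H)-one A3, anti to the menthyloxy group of A3, to give the cycloadduct A1.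
- In its favour: ring B, two skeletal bonds and three centres arise in one neutral, pericyclic step. The cis C1/C2 relation follows from the endo rule. C4 is present from the start, so no late substitution at C4a is needed. On that point, and in bond economy of the key step, this alternative is better than the chosen plan.
- Against it here: A1 is cis-fused at C2/C3, so C3 must later be inverted after the acetal carbon is unmasked as an aldehyde; this costs steps and rests on a thermodynamic preference. A2, with three oxygens on ring A and one of them next to the four-membered ring, is itself a multistep target.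
- Comparison: the chosen plan sets C1 and C2 by one auxiliary and C3 correctly at once, from commercial pieces. Overall the alternative should be longer, although its key step is the more powerful one.

Alternative 2: The cut runs through C1–C2 and O8–C9. Forward, Cs2CO3 would eliminate sulfinate from racemic 2-(allyloxy)-3-methoxy-6-[(4-methylphenylsulfonyl)(3,4,5-trimethoxyphenyl)methyl]phenol A5 to give an o-quinone methide. A chiral triazolium-derived carbene would convert methyl (E)-4-oxobut-2-enoate A6 into an azolium enolate that adds through C2 to C1 of the quinone methide from A5; acylation of O8 by C9 releases the catalyst and closes the dihydrocoumarin A4.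
- In its favour: it is catalytic, needs no stoichiometric auxiliary or copper, and starts from a racemic precursor; on these points it is equal or better. A4 has the same oxidation pattern at C9/C10 as 17, and O8 is masked by the lactone itself.
- Against it here: annulations of this type would be expected to favour the cis dihydrocoumarin, so the trans isomer A4 would depend on a later epimerisation at C2 that the catalyst does not control. Reductive opening of the aryl ester frees O8–H, which must be protected again before C4 is introduced, or substitution would be directed to C5.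
- Comparison: the end game (C4 onto C4a, closure at C3) is the same as in the chosen plan, with extra protecting-group steps. The chosen plan is the more predictable one in diastereocontrol, the alternative the more economical one in chiral material.

Alternative 3: The cut is C3–C4, with C4 already on ring A as an aldehyde. Forward, a triazolium-derived carbene would turn the aldehyde of dimethyl (E)-2-[(S)-[2,3-bis(benzyloxy)-6-formyl-4-methoxyphenyl](3,4,5-trimethoxyphenyl)methyl]but-2-enedioate A8 into an acyl anion equivalent. This adds to C3 (intramolecular Stetter reaction, six-membered ring) and gives the 4-oxotetralin diester A7 after equilibration of C2 and C3.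
- In its favour: ring closure under mild organocatalysis. C4 is in place from the start, so no formylation at C4a is needed, and on that point it is better. Both C2 and C3 are epimerisable in A7, and the most stable arrangement should equal the target's as long as the peri oxygen on C8 keeps the C1 aryl group pseudoaxial. This matches the thermodynamic support that the chosen plan has at C3.
- Against it here: C1 is neither formed nor controlled in the key step. A8 must already be enantioenriched at the diarylmethine carbon, which needs an asymmetric step of its own. The enolisable 4-oxo diester can oxidise to a naphthol, and the C4 ketone must still be removed.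
- Comparison: removal of the C4 oxygen is comparable in both plans. The alternative is weaker in absolute control and needs more steps before its key step.

Key step: step 5

Assumption: the carbinol centre at C4 formed in step 11 is carried as both epimers (drawn without configuration), because it is removed in step 13.

## Route

Step 1
Reactants: 1 2,3-dihydroxy-4-methoxybenzaldehyde; 2 allyl bromide
Product: 4 3-(allyloxy)-2-hydroxy-4-methoxybenzaldehyde, via disodium diphenolate 3 (not isolated)
Conditions: NaH (2.1 equiv), DMSO, 20 °C; then allyl bromide (1.0 equiv), 20 °C; aq. HCl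
Reagents that add atoms: allyl bromide (2), C=CCBr
Why: Williamson ether synthesis on the dianion: the oxide on C3 of the aldehyde (O7) is not conjugated with the formyl group and is the more nucleophilic, so the single equivalent of halide is taken there while the chelated oxide ortho to the formyl group (O8) stays free.

Step 2
Reactants: 4 3-(allyloxy)-2-hydroxy-4-methoxybenzaldehyde; 5 benzyl bromide
Product: 6 3-(allyloxy)-2-(benzyloxy)-4-methoxybenzaldehyde
Conditions: BnBr, K2CO3, DMF, 60 °C
Reagents that add atoms: benzyl bromide (5), BrCc1ccccc1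
Why: Williamson ether synthesis of the remaining hydrogen-bonded phenol (O8), which needs warm DMF; the allyl ether and the aldehyde are inert to carbonate.

Step 3
Reactants: 6 3-(allyloxy)-2-(benzyloxy)-4-methoxybenzaldehyde; 7 malonic acid
Product: 8 (E)-3-[3-(allyloxy)-2-(benzyloxy)-4-methoxyphenyl]prop-2-enoic acid
Conditions: malonic acid, pyridine, piperidine (cat.), 90 °C
Reagents that add atoms: malonic acid (7), OC(=O)CC(=O)O
Why: Knoevenagel–Doebner condensation with decarboxylation gives the (E)-cinnamic acid (C1=C2, C9); the temperature is far below that of a Claisen rearrangement of the allyl aryl ether.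

Step 4
Reactants: 8 (E)-3-[3-(allyloxy)-2-(benzyloxy)-4-methoxyphenyl]prop-2-enoic acid; 9 pivaloyl chloride; 10 (R)-4-benzyloxazolidin-2-one
Product: 12 (R)-4-benzyl-3-[(E)-3-[3-(allyloxy)-2-(benzyloxy)-4-methoxyphenyl]acryloyl]oxazolidin-2-one, via pivalic mixed anhydride 11 (not isolated)
Conditions: PivCl, Et3N, THF, −20 °C; then 10, LiCl, 20 °C
Reagents that add atoms: (R)-4-benzyloxazolidin-2-one (10), O=C1N[C@H](Cc2ccccc2)CO1
Why: N-acylation through the mixed anhydride: the lithium-complexed oxazolidinone, deprotonated by Et3N, attacks the unhindered cinnamoyl carbonyl and not the pivaloyl one; the (E)-alkene is untouched.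

Step 5
Reactants: 12 (R)-4-benzyl-3-[(E)-3-[3-(allyloxy)-2-(benzyloxy)-4-methoxyphenyl]acryloyl]oxazolidin-2-one; 13 5-bromo-1,2,3-trimethoxybenzene; 14 tert-butyl bromoacetate
Product: 17 tert-butyl (3R,4S)-4-[3-(allyloxy)-2-(benzyloxy)-4-methoxyphenyl]-3-[(R)-4-benzyl-2-oxooxazolidine-3-carbonyl]-4-(3,4,5-trimethoxyphenyl)butanoate, via 3,4,5-trimethoxyphenylmagnesium bromide 15 (not isolated), via bromomagnesium imide enolate 16 (not isolated)
Conditions: Mg, THF, 40 °C (13 to 15); CuBr·SMe2 (1 equiv), THF/Me2S, −40 °C; 12, −40 → −15 °C; then DMPU, 14 (excess), −15 → 20 °C; aq. NH4Cl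
Reagents that add atoms: 5-bromo-1,2,3-trimethoxybenzene (13), COc1cc(Br)cc(OC)c1OC; tert-butyl bromoacetate (14), CC(C)(C)OC(=O)CBr
Why: Transmetalation of 15 with CuBr·SMe2 gives an arylcopper species that adds 1,4 to the magnesium-chelated s-cis imide 12 and forms C1–C1′ by reductive elimination, which leaves the chelated (Z)-enolate 16; activated by DMPU, 16 displaces bromide from 14 (SN2) and forms C2–C3. The closest known reaction type is the copper-mediated conjugate addition of aryl Grignard reagents to N-enoyl oxazolidinones with trapping of the enolate by an electrophile, combined with the auxiliary-controlled alkylation of imide enolates; no ring is closed. C1 is controlled by the benzyl group of the (R)-oxazolidinone, which covers one face of the chelated enoyl plane, so the aryl group enters from the other face and C1 becomes S. C2 is controlled by the same benzyl group, which shields the same face of the planar enolate, so C3 enters on the side already taken by the aryl group and C2 becomes R in 17. Because both groups add to one face of the (E)-alkene, the C1 aryl group and C9 will stand cis on ring B after the later closure through C3. The step needs 1,4- over 1,2-addition (secured by copper and the imide), one enolate geometry (secured by s-cis chelation) and a single C-alkylation (the hindered tertiary C2–H of 17 is not re-enolised). Ring A has only the O8 benzyl ether ortho to the alkene at this stage (C4a still carries hydrogen), which keeps the beta carbon open to attack, and the allyl and benzyl ethers are inert at these temperatures.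

Step 6
Reactants: 17 tert-butyl (3R,4S)-4-[3-(allyloxy)-2-(benzyloxy)-4-methoxyphenyl]-3-[(R)-4-benzyl-2-oxooxazolidine-3-carbonyl]-4-(3,4,5-trimethoxyphenyl)butanoate
Product: 18 tert-butyl (3R,4S)-4-[3-(allyloxy)-2-(benzyloxy)-4-methoxyphenyl]-3-(hydroxymethyl)-4-(3,4,5-trimethoxyphenyl)butanoate
Conditions: LiBH4, MeOH (1 equiv), THF, 0 °C; aq. NH4Cl
Reagents that add atoms: none
Why: Reductive cleavage of the auxiliary: hydride attacks the lithium-activated exocyclic imide carbonyl (C9) and releases 10 for recovery, while the hindered tert-butyl ester is not reduced at 0 °C; the neutral work-up avoids lactonisation and C1/C2 are untouched.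

Step 7
Reactants: 18 tert-butyl (3R,4S)-4-[3-(allyloxy)-2-(benzyloxy)-4-methoxyphenyl]-3-(hydroxymethyl)-4-(3,4,5-trimethoxyphenyl)butanoate; 9 pivaloyl chloride
Product: 19 tert-butyl (3R,4S)-4-[3-(allyloxy)-2-(benzyloxy)-4-methoxyphenyl]-3-[(pivaloyloxy)methyl]-4-(3,4,5-trimethoxyphenyl)butanoate
Conditions: PivCl, pyridine, DMAP (cat.), CH2Cl2, 0 → 20 °C
Reagents that add atoms: pivaloyl chloride (9), CC(C)(C)C(=O)Cl
Why: Acylation of the only free hydroxyl under non-alkoxide conditions, so O9 cannot close a γ-lactone onto C10 (which would later force a cis ring fusion at C2/C3); the pivalate has no alpha hydrogen, survives hot acetic acid, carbonate and amide base, and is removed by LiAlH4 in step 12.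

Step 8
Reactants: 19 tert-butyl (3R,4S)-4-[3-(allyloxy)-2-(benzyloxy)-4-methoxyphenyl]-3-[(pivaloyloxy)methyl]-4-(3,4,5-trimethoxyphenyl)butanoate
Product: 20 tert-butyl (3R,4S)-4-[2-(benzyloxy)-3-hydroxy-4-methoxyphenyl]-3-[(pivaloyloxy)methyl]-4-(3,4,5-trimethoxyphenyl)butanoate
Conditions: Pd(PPh3)4 (cat.), morpholine, THF, 20 °C
Reagents that add atoms: none
Why: Tsuji–Trost deallylation: zerovalent palladium inserts into the allyl–O7 bond and morpholine captures the allyl group; the benzyl ether, both esters and the stereocentres are unaffected.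

Step 9
Reactants: 20 tert-butyl (3R,4S)-4-[2-(benzyloxy)-3-hydroxy-4-methoxyphenyl]-3-[(pivaloyloxy)methyl]-4-(3,4,5-trimethoxyphenyl)butanoate; 21 hexamethylenetetramine
Product: 22 tert-butyl (3R,4S)-4-[2-(benzyloxy)-6-formyl-3-hydroxy-4-methoxyphenyl]-3-[(pivaloyloxy)methyl]-4-(3,4,5-trimethoxyphenyl)butanoate
Conditions: hexamethylenetetramine, AcOH, 100 °C; then H2O, 100 °C
Reagents that add atoms: hexamethylenetetramine (21), C1N2CN3CN1CN(C2)C3; water, O
Why: Duff formylation: the free O7–H is the only phenol and both of its ortho carbons (C6, C8) are substituted, so aminomethylation, hydride shift and hydrolysis deliver the formyl group (C4) to the para carbon C4a. The ether-only positions (C5, pendant ring) are much less reactive toward this weak electrophile, and acetic acid rather than trifluoroacetic acid spares the O8 benzyl ether, the tert-butyl ester and the pivalate.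

Step 10
Reactants: 22 tert-butyl (3R,4S)-4-[2-(benzyloxy)-6-formyl-3-hydroxy-4-methoxyphenyl]-3-[(pivaloyloxy)methyl]-4-(3,4,5-trimethoxyphenyl)butanoate; 5 benzyl bromide
Product: 23 tert-butyl (3R,4S)-4-[2,3-bis(benzyloxy)-6-formyl-4-methoxyphenyl]-3-[(pivaloyloxy)methyl]-4-(3,4,5-trimethoxyphenyl)butanoate
Conditions: BnBr, K2CO3, DMF, 20 °C
Reagents that add atoms: benzyl bromide (5), BrCc1ccccc1
Why: Williamson ether synthesis of the acidic para-formyl phenol; capping O7 prevents formation of a phenoxide that would deactivate the aldehyde in the next step, and the group leaves in step 13 together with the O8 benzyl group.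

Step 11
Reactants: 23 tert-butyl (3R,4S)-4-[2,3-bis(benzyloxy)-6-formyl-4-methoxyphenyl]-3-[(pivaloyloxy)methyl]-4-(3,4,5-trimethoxyphenyl)butanoate
Product: 24 tert-butyl 7,8-bis(benzyloxy)-4-hydroxy-6-methoxy-2-[(pivaloyloxy)methyl]-1-(3,4,5-trimethoxyphenyl)-1,2,3,4-tetrahydronaphthalene-3-carboxylate (target locants; C1–C3 as in 26; C4 epimers)
Conditions: 23 added to LiN(SiMe3)2, THF, −78 °C; aq. NH4Cl at −78 °C
Reagents that add atoms: none
Why: Intramolecular aldol addition of the C3 ester enolate to the C4 aldehyde closes ring B (six-membered, enolate exocyclic). Allylic 1,3-strain holds C2–H in the enolate plane and the tether through C1 fixes the attacking face, so C10 ends equatorial and trans to C9, which is also the thermodynamically preferred arrangement; the cold quench prevents loss of water, and the pivalate is inert.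

Step 12
Reactants: 24 tert-butyl 7,8-bis(benzyloxy)-4-hydroxy-6-methoxy-2-[(pivaloyloxy)methyl]-1-(3,4,5-trimethoxyphenyl)-1,2,3,4-tetrahydronaphthalene-3-carboxylate
Product: 25 [7,8-bis(benzyloxy)-4-hydroxy-6-methoxy-1-(3,4,5-trimethoxyphenyl)-1,2,3,4-tetrahydronaphthalene-2,3-diyl]dimethanol (target locants; C1–C3 as in 26; C4 epimers)
Conditions: LiAlH4, THF, 0 → 20 °C; aq. KNaC4H4O6
Reagents that add atoms: none
Why: Hydride reduction converts the tert-butyl ester into the C10 alcohol and cleaves the pivalate to the C9 alcohol; benzyl ethers survive, and afterwards no stereocentre is alpha to a carbonyl group.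

Step 13
Reactants: 25 [7,8-bis(benzyloxy)-4-hydroxy-6-methoxy-1-(3,4,5-trimethoxyphenyl)-1,2,3,4-tetrahydronaphthalene-2,3-diyl]dimethanol
Product: 26 (1S,2S,3S)-2,3-bis(hydroxymethyl)-6-methoxy-1-(3,4,5-trimethoxyphenyl)-1,2,3,4-tetrahydronaphthalene-7,8-diol
Conditions: H2 (3 bar), Pd/C, EtOH/AcOH, 40 °C
Reagents that add atoms: none
Why: Catalytic hydrogenolysis removes both benzyl ethers and the benzylic C4–O bond, which is activated by the para O7–H freed in the same flask; C1–C3 carry no reducible group, and isolation by filtration and evaporation suits the air-sensitive catechol.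

## Compound list

1 | 2,3-dihydroxy-4-methoxybenzaldehyde | COc1ccc(C=O)c(O)c1O | starting material
2 | allyl bromide | C=CCBr | starting material
3 | disodium 3-formyl-6-methoxybenzene-1,2-diolate (formed in situ) | COc1ccc(C=O)c([O-])c1[O-].[Na+].[Na+] | intermediate
4 | 3-(allyloxy)-2-hydroxy-4-methoxybenzaldehyde | COc1ccc(C=O)c(O)c1OCC=C | intermediate
5 | benzyl bromide | BrCc1ccccc1 | starting material
6 | 3-(allyloxy)-2-(benzyloxy)-4-methoxybenzaldehyde | COc1ccc(C=O)c(OCc2ccccc2)c1OCC=C | intermediate
7 | malonic acid | OC(=O)CC(=O)O | starting material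
8 | (E)-3-[3-(allyloxy)-2-(benzyloxy)-4-methoxyphenyl]prop-2-enoic acid | COc1ccc(/C=C/C(=O)O)c(OCc2ccccc2)c1OCC=C | intermediate
9 | pivaloyl chloride | CC(C)(C)C(=O)Cl | starting material
10 | (R)-4-benzyloxazolidin-2-one | O=C1N[C@H](Cc2ccccc2)CO1 | starting material
11 | (E)-3-[3-(allyloxy)-2-(benzyloxy)-4-methoxyphenyl]acrylic pivalic anhydride (formed in situ) | COc1ccc(/C=C/C(=O)OC(=O)C(C)(C)C)c(OCc2ccccc2)c1OCC=C | intermediate
12 | (R)-4-benzyl-3-[(E)-3-[3-(allyloxy)-2-(benzyloxy)-4-methoxyphenyl]acryloyl]oxazolidin-2-one | COc1ccc(/C=C/C(=O)N2[C@H](Cc3ccccc3)COC2=O)c(OCc2ccccc2)c1OCC=C | intermediate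
13 | 5-bromo-1,2,3-trimethoxybenzene | COc1cc(Br)cc(OC)c1OC | starting material
14 | tert-butyl bromoacetate | CC(C)(C)OC(=O)CBr | starting material
15 | 3,4,5-trimethoxyphenylmagnesium bromide (formed in situ) | COc1cc([Mg]Br)cc(OC)c1OC | intermediate
16 | bromomagnesium (Z)-enolate of the (3S)-3,3-diarylpropanoyl imide (formed in situ; C1 S) | COc1ccc(c(OCc2ccccc2)c1OCC=C)[C@H](c1cc(OC)c(OC)c(OC)c1)/C=C(\O[Mg]Br)N1[C@H](Cc2ccccc2)COC1=O | intermediate
17 | tert-butyl (3R,4S)-4-[3-(allyloxy)-2-(benzyloxy)-4-methoxyphenyl]-3-[(R)-4-benzyl-2-oxooxazolidine-3-carbonyl]-4-(3,4,5-trimethoxyphenyl)butanoate | COc1ccc(c(OCc2ccccc2)c1OCC=C)[C@H](c1cc(OC)c(OC)c(OC)c1)[C@H](C(=O)N1[C@H](Cc2ccccc2)COC1=O)CC(=O)OC(C)(C)C | intermediate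
18 | tert-butyl (3R,4S)-4-[3-(allyloxy)-2-(benzyloxy)-4-methoxyphenyl]-3-(hydroxymethyl)-4-(3,4,5-trimethoxyphenyl)butanoate | COc1ccc(c(OCc2ccccc2)c1OCC=C)[C@H](c1cc(OC)c(OC)c(OC)c1)[C@H](CO)CC(=O)OC(C)(C)C | intermediate
19 | tert-butyl (3R,4S)-4-[3-(allyloxy)-2-(benzyloxy)-4-methoxyphenyl]-3-[(pivaloyloxy)methyl]-4-(3,4,5-trimethoxyphenyl)butanoate | COc1ccc(c(OCc2ccccc2)c1OCC=C)[C@H](c1cc(OC)c(OC)c(OC)c1)[C@H](COC(=O)C(C)(C)C)CC(=O)OC(C)(C)C | intermediate
20 | tert-butyl (3R,4S)-4-[2-(benzyloxy)-3-hydroxy-4-methoxyphenyl]-3-[(pivaloyloxy)methyl]-4-(3,4,5-trimethoxyphenyl)butanoate | COc1ccc(c(OCc2ccccc2)c1O)[C@H](c1cc(OC)c(OC)c(OC)c1)[C@H](COC(=O)C(C)(C)C)CC(=O)OC(C)(C)C | intermediate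
21 | hexamethylenetetramine | C1N2CN3CN1CN(C2)C3 | starting material
22 | tert-butyl (3R,4S)-4-[2-(benzyloxy)-6-formyl-3-hydroxy-4-methoxyphenyl]-3-[(pivaloyloxy)methyl]-4-(3,4,5-trimethoxyphenyl)butanoate | COc1cc(C=O)c(c(OCc2ccccc2)c1O)[C@H](c1cc(OC)c(OC)c(OC)c1)[C@H](COC(=O)C(C)(C)C)CC(=O)OC(C)(C)C | intermediate
23 | tert-butyl (3R,4S)-4-[2,3-bis(benzyloxy)-6-formyl-4-methoxyphenyl]-3-[(pivaloyloxy)methyl]-4-(3,4,5-trimethoxyphenyl)butanoate | COc1cc(C=O)c(c(OCc2ccccc2)c1OCc1ccccc1)[C@H](c1cc(OC)c(OC)c(OC)c1)[C@H](COC(=O)C(C)(C)C)CC(=O)OC(C)(C)C | intermediate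
24 | tert-butyl 7,8-bis(benzyloxy)-4-hydroxy-6-methoxy-2-[(pivaloyloxy)methyl]-1-(3,4,5-trimethoxyphenyl)-1,2,3,4-tetrahydronaphthalene-3-carboxylate (target locants; aryl and C9 cis, C9 and C10 trans, absolute configuration at C1–C3 as in 26; both C4 epimers) | COc1cc2c(c(OCc3ccccc3)c1OCc1ccccc1)[C@H](c1cc(OC)c(OC)c(OC)c1)[C@H](COC(=O)C(C)(C)C)[C@@H](C(=O)OC(C)(C)C)C2O | intermediate
25 | [7,8-bis(benzyloxy)-4-hydroxy-6-methoxy-1-(3,4,5-trimethoxyphenyl)-1,2,3,4-tetrahydronaphthalene-2,3-diyl]dimethanol (target locants; C1–C3 as in 26; both C4 epimers) | COc1cc2c(c(OCc3ccccc3)c1OCc1ccccc1)[C@H](c1cc(OC)c(OC)c(OC)c1)[C@H](CO)[C@@H](CO)C2O | intermediate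
26 | (1S,2S,3S)-2,3-bis(hydroxymethyl)-6-methoxy-1-(3,4,5-trimethoxyphenyl)-1,2,3,4-tetrahydronaphthalene-7,8-diol (CNP0188980.2; target locants) | COc1cc2c(c(O)c1O)[C@H](c1cc(OC)c(OC)c(OC)c1)[C@H](CO)[C@@H](CO)C2 | target

## Step count and least certain steps

Total: 13 steps. Longest linear sequence: 13 steps (1 to 26); all other inputs (2, 5, 7, 9, 10, 13, 14, 21) are commercial, and 10 is recovered in step 6.

Step 5 (key step). The most likely failure is incomplete C-alkylation. The bromomagnesium imide enolate is a weak nucleophile and C2 is flanked by the diarylmethyl group, so protonation at work-up or consumption of 14 by surplus arylmetal may outrun C2–C3 formation. A second risk is erosion of facial control if the polar additive loosens the chelate before C1–C1′ is complete. Fallback: divide the step. From 12, the conjugate addition alone (15, CuBr·SMe2, then NH4Cl) would give (R)-4-benzyl-3-[(3S)-3-[3-(allyloxy)-2-(benzyloxy)-4-methoxyphenyl]-3-(3,4,5-trimethoxyphenyl)propanoyl]oxazolidin-2-one F1. After purification, the sodium (Z)-enolate of F1 (NaN(SiMe3)2, THF, −78 °C) would be alkylated with 14 under the same auxiliary control, which returns to the route at 17.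

Step 9. The most likely failure is substitution at the wrong carbon or none at all: C4a is para to the free phenol but lies next to the branched C1 substituent, whereas C5 is ortho and para to two ether oxygens. Competing attack at C5 or on the pendant ring, sluggish reaction in acetic acid, or partial loss of the tert-butyl ester are possible. Fallback: halogenation and metalation in place of electrophilic formylation. From 20, I2/morpholine (which reacts through the phenoxide, whose ortho carbons are blocked) would give tert-butyl (3R,4S)-4-[2-(benzyloxy)-3-hydroxy-6-iodo-4-methoxyphenyl]-3-[(pivaloyloxy)methyl]-4-(3,4,5-trimethoxyphenyl)butanoate F2. BnBr/K2CO3 would convert F2 into tert-butyl (3R,4S)-4-[2,3-bis(benzyloxy)-6-iodo-4-methoxyphenyl]-3-[(pivaloyloxy)methyl]-4-(3,4,5-trimethoxyphenyl)butanoate F3. Iodine–magnesium exchange on F3 (iPrMgCl·LiCl, THF, −40 °C, cold enough to spare both esters) and DMF would return to the route at 23.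

Step 11. The most likely failure is reaction of the amide base at the aldehyde, loss of water from the aldolate to a dihydronaphthalene ester (which erases C3), acyl transfer from the pivalate, or erosion of C1 by deprotonation of the doubly benzylic C1–H, which the ortho formyl group acidifies. Fallback: close ring B by enolate alkylation, with C4 already a methylene and no carbonyl group ortho to C1. From 23, NaBH4 (MeOH/THF, 0 °C) would give tert-butyl (3R,4S)-4-[2,3-bis(benzyloxy)-6-(hydroxymethyl)-4-methoxyphenyl]-3-[(pivaloyloxy)methyl]-4-(3,4,5-trimethoxyphenyl)butanoate F4. MsCl/Et3N with LiCl would convert F4 into tert-butyl (3R,4S)-4-[2,3-bis(benzyloxy)-6-(chloromethyl)-4-methoxyphenyl]-3-[(pivaloyloxy)methyl]-4-(3,4,5-trimethoxyphenyl)butanoate F5. LiN(SiMe3)2 (THF, −78 → 0 °C) would then close ring B of F5 by six-membered exo displacement, under the same allylic-strain control, to tert-butyl 7,8-bis(benzyloxy)-6-methoxy-2-[(pivaloyloxy)methyl]-1-(3,4,5-trimethoxyphenyl)-1,2,3,4-tetrahydronaphthalene-3-carboxylate F6. H2 over Pd/C would turn F6 into tert-butyl 7,8-dihydroxy-6-methoxy-2-[(pivaloyloxy)methyl]-1-(3,4,5-trimethoxyphenyl)-1,2,3,4-tetrahydronaphthalene-3-carboxylate F7. LiAlH4 in excess (THF, under argon, acidic work-up) would reduce both esters of F7 and reach the end of the route at 26.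

Step 13. The most likely failure is that cleavage of the C4–O bond lags behind debenzylation, or that acid promotes dehydration toward C3=C4 followed by unselective hydrogenation, which would scramble C3. Fallback: remove the C4 oxygen by ionic hydrogenation while the phenols are still benzylated. From 25, Et3SiH/CF3CO2H (CH2Cl2, 0 °C; then K2CO3/MeOH to cleave any trifluoroacetates) would give [7,8-bis(benzyloxy)-6-methoxy-1-(3,4,5-trimethoxyphenyl)-1,2,3,4-tetrahydronaphthalene-2,3-diyl]dimethanol F8. Plain hydrogenolysis of F8 (H2, Pd/C, EtOH) would then arrive at 26.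

Step 1. The most likely failure is poor site selectivity (alkylation at O8 or at both oxygens) through proton and cation exchange between the two phenoxides. Fallback: reverse the order and rely on acidity instead of nucleophilicity. From 1, one equivalent of NaH (DMSO) deprotonates only the more acidic hydroxyl ortho to the formyl group, and BnBr would give 2-(benzyloxy)-3-hydroxy-4-methoxybenzaldehyde F9. Allyl bromide/K2CO3 (DMF) would convert F9 into 6, where the route is rejoined.

## Further compounds

F1 | step 5 | (R)-4-benzyl-3-[(3S)-3-[3-(allyloxy)-2-(benzyloxy)-4-methoxyphenyl]-3-(3,4,5-trimethoxyphenyl)propanoyl]oxazolidin-2-one | COc1ccc(c(OCc2ccccc2)c1OCC=C)[C@H](c1cc(OC)c(OC)c(OC)c1)CC(=O)N1[C@H](Cc2ccccc2)COC1=O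
F2 | step 9 | tert-butyl (3R,4S)-4-[2-(benzyloxy)-3-hydroxy-6-iodo-4-methoxyphenyl]-3-[(pivaloyloxy)methyl]-4-(3,4,5-trimethoxyphenyl)butanoate | COc1cc(I)c(c(OCc2ccccc2)c1O)[C@H](c1cc(OC)c(OC)c(OC)c1)[C@H](COC(=O)C(C)(C)C)CC(=O)OC(C)(C)C
F3 | step 9 | tert-butyl (3R,4S)-4-[2,3-bis(benzyloxy)-6-iodo-4-methoxyphenyl]-3-[(pivaloyloxy)methyl]-4-(3,4,5-trimethoxyphenyl)butanoate | COc1cc(I)c(c(OCc2ccccc2)c1OCc1ccccc1)[C@H](c1cc(OC)c(OC)c(OC)c1)[C@H](COC(=O)C(C)(C)C)CC(=O)OC(C)(C)C
F4 | step 11 | tert-butyl (3R,4S)-4-[2,3-bis(benzyloxy)-6-(hydroxymethyl)-4-methoxyphenyl]-3-[(pivaloyloxy)methyl]-4-(3,4,5-trimethoxyphenyl)butanoate | COc1cc(CO)c(c(OCc2ccccc2)c1OCc1ccccc1)[C@H](c1cc(OC)c(OC)c(OC)c1)[C@H](COC(=O)C(C)(C)C)CC(=O)OC(C)(C)C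
F5 | step 11 | tert-butyl (3R,4S)-4-[2,3-bis(benzyloxy)-6-(chloromethyl)-4-methoxyphenyl]-3-[(pivaloyloxy)methyl]-4-(3,4,5-trimethoxyphenyl)butanoate | COc1cc(CCl)c(c(OCc2ccccc2)c1OCc1ccccc1)[C@H](c1cc(OC)c(OC)c(OC)c1)[C@H](COC(=O)C(C)(C)C)CC(=O)OC(C)(C)C
F6 | step 11 | tert-butyl 7,8-bis(benzyloxy)-6-methoxy-2-[(pivaloyloxy)methyl]-1-(3,4,5-trimethoxyphenyl)-1,2,3,4-tetrahydronaphthalene-3-carboxylate (target locants; C1–C3 as in 26) | COc1cc2c(c(OCc3ccccc3)c1OCc1ccccc1)[C@H](c1cc(OC)c(OC)c(OC)c1)[C@H](COC(=O)C(C)(C)C)[C@@H](C(=O)OC(C)(C)C)C2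
F7 | step 11 | tert-butyl 7,8-dihydroxy-6-methoxy-2-[(pivaloyloxy)methyl]-1-(3,4,5-trimethoxyphenyl)-1,2,3,4-tetrahydronaphthalene-3-carboxylate (target locants; C1–C3 as in 26) | COc1cc2c(c(O)c1O)[C@H](c1cc(OC)c(OC)c(OC)c1)[C@H](COC(=O)C(C)(C)C)[C@@H](C(=O)OC(C)(C)C)C2
F8 | step 13 | [7,8-bis(benzyloxy)-6-methoxy-1-(3,4,5-trimethoxyphenyl)-1,2,3,4-tetrahydronaphthalene-2,3-diyl]dimethanol (target locants; C1–C3 as in 26) | COc1cc2c(c(OCc3ccccc3)c1OCc1ccccc1)[C@H](c1cc(OC)c(OC)c(OC)c1)[C@H](CO)[C@@H](CO)C2
F9 | step 1 | 2-(benzyloxy)-3-hydroxy-4-methoxybenzaldehyde | COc1ccc(C=O)c(OCc2ccccc2)c1O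
A1 | alternative 1 | endo, anti cycloadduct: 1-aryltetralin cis-fused at C2/C3 to the C9 lactone whose acetal carbon C10 carries the l-menthyloxy group (C1 and C2 as in 26, C3 epimeric) | COc1cc2c(c(OCc3ccccc3)c1OCc3ccccc3)[C@H](c1cc(OC)c(OC)c(OC)c1)[C@@H]5C(=O)O[C@@H](O[C@@H]6C[C@H](C)CC[C@H]6C(C)C)[C@@H]5C2
A2 | alternative 1 | 2,3-bis(benzyloxy)-4-methoxy-8-(3,4,5-trimethoxyphenyl)bicyclo[4.2.0]octa-1,3,5-triene (racemic) | COc1cc2c(c(OCc3ccccc3)c1OCc1ccccc1)C(c1cc(OC)c(OC)c(OC)c1)C2
A3 | alternative 1 | (5R)-5-[(1R,2S,5R)-menthyloxy]furan-2(5H)-one | O=C1C=C[C@H](O[C@@H]2C[C@H](C)CC[C@H]2C(C)C)O1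
A4 | alternative 2 | methyl 2-[(3R,4S)-8-(allyloxy)-7-methoxy-2-oxo-4-(3,4,5-trimethoxyphenyl)chroman-3-yl]acetate (trans) | COc1ccc2c(c1OCC=C)OC(=O)[C@H](CC(=O)OC)[C@H]2c1cc(OC)c(OC)c(OC)c1
A5 | alternative 2 | 2-(allyloxy)-3-methoxy-6-[(4-methylphenylsulfonyl)(3,4,5-trimethoxyphenyl)methyl]phenol (racemic) | COc1ccc(C(c2cc(OC)c(OC)c(OC)c2)S(=O)(=O)c2ccc(C)cc2)c(O)c1OCC=C
A6 | alternative 2 | methyl (E)-4-oxobut-2-enoate | COC(=O)/C=C/C=O
A7 | alternative 3 | dimethyl 7,8-bis(benzyloxy)-6-methoxy-4-oxo-1-(3,4,5-trimethoxyphenyl)-1,2,3,4-tetrahydronaphthalene-2,3-dicarboxylate (target locants; C1–C3 as in 26) | COc1cc2c(c(OCc3ccccc3)c1OCc3ccccc3)[C@H](c1cc(OC)c(OC)c(OC)c1)[C@H](C(=O)OC)[C@@H](C(=O)OC)C2=O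
A8 | alternative 3 | dimethyl (E)-2-[(S)-[2,3-bis(benzyloxy)-6-formyl-4-methoxyphenyl](3,4,5-trimethoxyphenyl)methyl]but-2-enedioate | COc1cc(C=O)c(c(OCc2ccccc2)c1OCc1ccccc1)[C@H](c1cc(OC)c(OC)c(OC)c1)/C(C(=O)OC)=C\C(=O)OC
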